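## Retrosynthetic overview

1. Target 8 ⇐ acetonide 7: the last step only unmasks the cis-diol (ketal hydrolysis).
2. 7 ⇐ dibenzoate 5: the key C–O bond is made by an oxygen-transposing ene hydroxylation with singlet oxygen. This one step adds the fourth ring oxygen, sets the fourth stereocentre and moves the alkene from C1=C2 to C1=C6.
3. 5 ⇐ diol 4 ⇐ ester 3 ⇐ (−)-shikimic acid 1: both benzoates go on in one acylation, and the other three stereocentres of 8 are those of shikimic acid, never touched.
4. Rings: the cyclohexene is never built; it is the ring of 1. The only ring formed is the temporary dioxolane (step 1), opened again in step 5.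

Assumption: locants in the discussion follow shikimic acid numbering for all intermediates (C1 = ring carbon bearing the exocyclic carbon C7; C3, C4, C5 = the original carbinol carbons). Under it the target's free allylic OH is on C2 and its ring benzoate on C5.

## Route

Step 1
Reactants: 1 (−)-shikimic acid
Product: 3 methyl 3,4-O-isopropylidene shikimate, via methyl shikimate 2 (not isolated)
Conditions: MeOH, CSA (5 mol %), reflux; evaporate; 2,2-dimethoxypropane, acetone, CSA, rt (same flask)
Reagents that add atoms: methanol (CO); 2,2-dimethoxypropane (COC(C)(C)OC)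
Why: Fischer esterification, then acid-catalysed transketalisation, which under equilibrium closes the dioxolane only on the cis-3,4-diol (a trans-4,5 fusion is strained); no stereocentre is touched.

Step 2
Reactants: 3 methyl 3,4-O-isopropylidene shikimate
Product: 4 [(3R,4S,5R)-5-hydroxy-3,4-(isopropylidenedioxy)cyclohex-1-en-1-yl]methanol
Conditions: i-Bu2AlH (3.5 equiv), CH2Cl2, −78 → 0 °C; aq. KNaC4H4O6 work-up
Reagents that add atoms: none
Why: Hydride reduction of the conjugated ester in the 1,2-sense by the electrophilic aluminium hydride, after the free 5-OH has taken one equivalent as its alkoxide; the ketal and the three stereocentres are untouched.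

Step 3
Reactants: 4 [(3R,4S,5R)-5-hydroxy-3,4-(isopropylidenedioxy)cyclohex-1-en-1-yl]methanol
Product: 5 [(3R,4S,5R)-5-(benzoyloxy)-3,4-(isopropylidenedioxy)cyclohex-1-en-1-yl]methyl benzoate
Conditions: BzCl (2.5 equiv), pyridine, DMAP (cat.), CH2Cl2, 0 °C → rt
Reagents that add atoms: benzoyl chloride (O=C(Cl)c1ccccc1)
Why: DMAP-catalysed O-acylation esterifies the only two free hydroxyls (primary allylic and secondary C5), so both benzoates of the target are installed at once with retention at C5.

Step 4
Reactants: 5 [(3R,4S,5R)-5-(benzoyloxy)-3,4-(isopropylidenedioxy)cyclohex-1-en-1-yl]methyl benzoate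
Product: 7 [(3R,4S,5R,6S)-3-(benzoyloxy)-6-hydroxy-4,5-(isopropylidenedioxy)cyclohex-1-en-1-yl]methyl benzoate, via allylic hydroperoxide 6 (not isolated)
Conditions: O2 (1 atm), 5,10,15,20-tetraphenylporphyrin (metal-free, 1 mol %), CH2Cl2, white LEDs, 0 °C; then PPh3 (1.2 equiv), 0 °C → rt
Reagents that add atoms: dioxygen (O=O)
Why: Proposed new method: a Schenck ene hydroxylation (singlet-oxygen ene reaction, then phosphine reduction of the hydroperoxide) on a 1-(acyloxymethyl)cyclohexene that carries oxygen on every other allylic carbon, a substrate class on which it has not been shown; singlet oxygen should attack the ring face opposite the cis-fused dioxolane (the pseudo-axial O3 shields the other face), bond to the less substituted C2 and take the syn pseudo-axial hydrogen on C6, because the two competing allylic hydrogens (H3 and those of CH2OBz) are each geminal to oxygen and CH2OBz sits on the lone side of the alkene, both of which suppress abstraction, so the new C2–O bond forms trans to O3 and the alkene moves to C1=C6; the closest known reaction type is the singlet-oxygen ene reaction of 1-methylcyclohexene and of acyclic allylic ethers and esters.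

Step 5
Reactants: 7 [(3R,4S,5R,6S)-3-(benzoyloxy)-6-hydroxy-4,5-(isopropylidenedioxy)cyclohex-1-en-1-yl]methyl benzoate
Product: 8 [(3R,4R,5R,6S)-3-(benzoyloxy)-4,5,6-trihydroxycyclohex-1-en-1-yl]methyl benzoate (CNP0178138.1)
Conditions: TFA/H2O (9:1), CH2Cl2, 0 °C, 30 min
Reagents that add atoms: none
Why: Acid-catalysed ketal hydrolysis (acetonide deprotection) breaks only the ketal C–O bonds, so all four stereocentres are kept; the benzoates survive brief cold aqueous acid, which does not promote the acyl shift that base would.

## Compound list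

1 | (−)-shikimic acid, (3R,4S,5R)-3,4,5-trihydroxycyclohex-1-ene-1-carboxylic acid | OC(=O)C1=C[C@@H](O)[C@@H](O)[C@H](O)C1 | starting material
2 | methyl shikimate, methyl (3R,4S,5R)-3,4,5-trihydroxycyclohex-1-ene-1-carboxylate | COC(=O)C1=C[C@@H](O)[C@@H](O)[C@H](O)C1 | intermediate (not isolated)
3 | methyl 3,4-O-isopropylidene shikimate (cis-fused dioxolane on O3/O4, free 5-OH trans to O4) | COC(=O)C1=C[C@H]2OC(C)(C)O[C@H]2[C@H](O)C1 | intermediate
4 | [(3R,4S,5R)-5-hydroxy-3,4-(isopropylidenedioxy)cyclohex-1-en-1-yl]methanol | OCC1=C[C@H]2OC(C)(C)O[C@H]2[C@H](O)C1 | intermediate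
5 | [(3R,4S,5R)-5-(benzoyloxy)-3,4-(isopropylidenedioxy)cyclohex-1-en-1-yl]methyl benzoate | O=C(OCC1=C[C@H]2OC(C)(C)O[C@H]2[C@H](OC(=O)c2ccccc2)C1)c1ccccc1 | intermediate
6 | allylic hydroperoxide: the 6-hydroperoxy analogue of 7 (OOH in place of the 6-OH, same spatial arrangement, trans to the dioxolane) | O=C(OCC1=C[C@@H](OC(=O)c2ccccc2)[C@@H]2OC(C)(C)O[C@@H]2[C@H]1OO)c1ccccc1 | intermediate (not isolated)
7 | [(3R,4S,5R,6S)-3-(benzoyloxy)-6-hydroxy-4,5-(isopropylidenedioxy)cyclohex-1-en-1-yl]methyl benzoate (6-OH trans to the dioxolane, cis to the 3-benzoate) | O=C(OCC1=C[C@@H](OC(=O)c2ccccc2)[C@@H]2OC(C)(C)O[C@@H]2[C@H]1O)c1ccccc1 | intermediate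
8 | [(3R,4R,5R,6S)-3-(benzoyloxy)-4,5,6-trihydroxycyclohex-1-en-1-yl]methyl benzoate (3,4-trans; 4,5-cis; 5,6-trans) | O=C(OCC1=C[C@@H](OC(=O)c2ccccc2)[C@H](O)[C@H](O)[C@H]1O)c1ccccc1 | target

## Step count and risks

Total steps: 5. Longest linear sequence: 5 (1 → 3 → 4 → 5 → 7 → 8).

**Step 4 (proposed new ene hydroxylation): the most likely to fail.** The risks are low reactivity of the oxygen-flanked alkene and imperfect site or face selectivity. The fallback uses known chemistry, sets out from 5 and comes back at 8. OsO4 (2 mol %) with N-methylmorpholine N-oxide in acetone/H2O dihydroxylates 5 on the face opposite the dioxolane to give the cis-1,2-diol F1 (tertiary C1–OH, secondary C2–OH trans to O3). Et3SiCl and imidazole in DMF silylate only the secondary hydroxyl to give the triethylsilyl ether F2. Burgess reagent in toluene at 60 °C dehydrates the tertiary alcohol by syn-elimination; the only ring hydrogen syn to that oxygen is on C6 (H2 is anti), which gives the silyl-protected cyclohexene F3, the triethylsilyl ether of 7. The acid conditions of step 5 then remove the silyl group and the acetonide together to give 8.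

**Step 5 (acetonide hydrolysis next to an allylic benzoate and a free allylic alcohol).** The risks are benzoate shift to the neighbouring hydroxyl and allylic solvolysis. The fallback changes the protecting-group plan so that the final unmasking is a buffered fluoride desilylation; it sets out from 5 and comes back at 8. The acetonide is hydrolysed at the stage of 5 (80% aq. AcOH, 40 °C), where the secondary benzoate is not yet allylic and no allylic alcohol is present, to give the cis-diol dibenzoate F4. Et3SiOTf and 2,6-lutidine give the bis(triethylsilyl) ether F5. The photooxygenation of step 4 gives the bis-silyl hydroperoxide F6 (not isolated), which PPh3 reduces to the bis-silyl allylic alcohol F7. HF·pyridine in THF/pyridine at 0 °C removes both silyl groups to give 8.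

**Step 2 (aluminium hydride reduction with a free hydroxyl and a ketal present).** The risks are incomplete reduction, 1,4-reduction and a difficult isolation of the polar diol. The fallback reduces an activated acid with borohydride instead; it sets out from 3 and comes back at 4. LiOH in THF/H2O saponifies 3 to the hydroxy acid F8. Isobutyl chloroformate and N-methylmorpholine in THF at −15 °C activate only the carboxylate as the mixed carbonic anhydride F9 (not isolated). NaBH4 in H2O at −15 °C reduces it in the 1,2-sense to 4.

## Further compounds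

F1 | step 4 | 1,2-diol of 5: [(1,2-cis)-1,2-dihydroxy-5-(benzoyloxy)-3,4-(isopropylidenedioxy)cyclohexyl]methyl benzoate, both new OH groups trans to the dioxolane | O=C(OC[C@@]1(O)[C@H](O)[C@H]2OC(C)(C)O[C@H]2[C@H](OC(=O)c2ccccc2)C1)c1ccccc1
F2 | step 4 | 2-O-triethylsilyl ether of F1 (tertiary C1–OH free) | O=C(OC[C@@]1(O)[C@H](O[Si](CC)(CC)CC)[C@H]2OC(C)(C)O[C@H]2[C@H](OC(=O)c2ccccc2)C1)c1ccccc1
F3 | step 4 | triethylsilyl ether of 7 | O=C(OCC1=C[C@@H](OC(=O)c2ccccc2)[C@@H]2OC(C)(C)O[C@@H]2[C@H]1O[Si](CC)(CC)CC)c1ccccc1
F4 | step 5 | [(3R,4R,5R)-5-(benzoyloxy)-3,4-dihydroxycyclohex-1-en-1-yl]methyl benzoate | O=C(OCC1=C[C@@H](O)[C@@H](O)[C@H](OC(=O)c2ccccc2)C1)c1ccccc1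
F5 | step 5 | 3,4-bis(triethylsilyl) ether of F4 | O=C(OCC1=C[C@@H](O[Si](CC)(CC)CC)[C@@H](O[Si](CC)(CC)CC)[C@H](OC(=O)c2ccccc2)C1)c1ccccc1
F6 | step 5 | 6-hydroperoxide from the ene reaction of F5 (4,5-bis(triethylsilyl) ether of the hydroperoxide corresponding to 8) | O=C(OCC1=C[C@@H](OC(=O)c2ccccc2)[C@H](O[Si](CC)(CC)CC)[C@H](O[Si](CC)(CC)CC)[C@H]1OO)c1ccccc1
F7 | step 5 | 4,5-bis(triethylsilyl) ether of 8 | O=C(OCC1=C[C@@H](OC(=O)c2ccccc2)[C@H](O[Si](CC)(CC)CC)[C@H](O[Si](CC)(CC)CC)[C@H]1O)c1ccccc1
F8 | step 2 | 3,4-O-isopropylidene shikimic acid | OC(=O)C1=C[C@H]2OC(C)(C)O[C@H]2[C@H](O)C1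
F9 | step 2 | isobutyl carbonic mixed anhydride of F8 | CC(C)COC(=O)OC(=O)C1=C[C@H]2OC(C)(C)O[C@H]2[C@H](O)C1
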